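Readings and results were computed for substances that don't exist.

Decide how to charge this flask by counting contact minutes. Read them from the two earlier runs.

| flask | starting material | reagent | protic impurity | remark | time |
|---|---|---|---|---|---|
| theta | 0.028 M | 0.056 M | 1.4 mM | run made earlier |  |
| beta | 0.056 M | 0.056 M | 1.4 mM | run made earlier |  |
| midnight | 0.028 M | 0.0560 M | 1.40 mM | everything together at the start | 40 min |
| noon | 0.028 M | 0.0560 M (in portions, 5, over 30 min) | 1.40 mM | first portion at the start, last at 30 min | 40 min |
| winter | 0.028 M | 0.0560 M (fed, over 30 min) | 1.40 mM | all else is in the flask from the start; the feed brings no volume worth counting | 40 min |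
| dusk | 0.028 M (fed, over 30 min) | 0.0560 M | 1.40 mM | all else is in the flask from the start; the feed brings no volume worth counting | 40 min |

| run | time / min | target / % |
|---|---|---|
| theta | 3.00 | 9.3 |
| theta | 5.00 | 12.9 |
| theta | 8.00 | 19.6 |
| theta | 15.0 | 30.8 |
| theta | 25.0 | 42.7 |
| theta | 40.0 | 52.9 |
| beta | 0.250 | 0 |
| beta | 0.833 | 0 |
| beta | 1.33 | 4.3 |
| beta | 2.00 | 5.5 |
| beta | 3.00 | 8.5 |
| beta | 4.00 | 10.3 |

(standard deviation of a reading: 1 percentage point)

- the numbers in the tables scatter by 1 percentage point (one standard deviation)

* the flask with the highest amount of target, in percent of the starting material charged ("all alike" if they lie within 1.5 percentage points) (midnight / noon / winter / dusk / all alike)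
* final target, as a percentage of the starting material charged, in midnight
* final target, as a percentage of the starting material charged, in noon
* final target, as a percentage of the starting material charged, in winter
* final target, as a percentage of the starting material charged, in dusk

Start with the starting material. At 3.00 min theta reads 9.3% and beta 8.5%, though beta holds twice the starting material. The gap is 0.8 percentage points against a scatter of 1 point. So take the early percent made per minute as independent of the charge. Assume further that each parcel of starting material walks theta's curve on its own clock.

Now reckon 25.0 min, the run time less half the feed time. Call it the contact minutes: the minutes of full reagent that the average parcel of starting material meets by the end.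

Midnight repeats theta, so read 52.9% at 40.0 min. In dusk the parcels enter evenly, so their stays run evenly from 10.0 min to 40 min, 25.0 min on average. Theta's curve bends over those stays, so average the curve and do not read it at the mean stay. Theta interpolates to 22.8% at the shortest stay, and trapezoids up to 40.0 min give 40.6%, less than the 42.7% read at the mean stay. In winter the starting material waits while reagent rises steadily. If the rate follows reagent in proportion, the sum is again 25.0 min. Noon's steps, one portion every 7.50 min, sum to the same.

That proportion is the weak link, since both runs hold 0.056 M of reagent and neither tests it. Reforge it. Let the rate follow reagent squared, and winter's sum drops to 20.0 min. Theta, interpolated there, gives 36.8%. Commit noon and winter to the midpoint, 39.8%. Dusk and midnight keep their values, as both hold full reagent from the start. Midnight comes out highest.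

The forecast, my own reckoning apart, says 53%, 38%, 37% and 41% for midnight, noon, winter and dusk, and picks midnight: “Adding everything at the start wins”. It sits below my number for noon and winter and above mine for dusk.

Midnight gives 52.3%, noon 40.6%, winter 39.5% and dusk 42.3%, so midnight holds the most.

    2 starting material → homo dimer (k = 0.405 M⁻¹ min⁻¹)
    reagent + tight pair → target (k = 96.1 M⁻¹ min⁻¹)
    tight pair ⇌ loose pair (K = 0.0409, k = 6.05 min⁻¹)
    starting material + protic impurity → quenched substrate (k = 24.3 M⁻¹ min⁻¹)
    reagent ⇌ dormant form (K = 0.312, k = 0.117 min⁻¹)
    reagent + loose pair → isomer of the product (k = 50.6 M⁻¹ min⁻¹)
    starting material ⇌ tight pair (K = 0.0180, k = 0.0549 min⁻¹)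

Dusk lies 1.7 points above the average of theta over its stays, and winter lies 3.2 points below theta's reading at 25.0 min. At 40.0 min homo dimer stands at 30.0% in winter and 13.8% in dusk. Use the clock once more on winter's neighbour with 0.014 M of reagent, a quarter of the charge. Its contact minutes are 6.25 min, where theta interpolates to 15.7%. That neighbour gave 16.8%.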